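At early times the spring flask does not add up: at 0.167 d the readings of Q, Z and L leave 11.0% of the charge unseen. Q is charged in the smaller amount, 20 mM against 26 mM of J, so we write its balance: charged Q stands as Q, Z, L or something unseen.

| flask | Q | J | remark | time |
|---|---|---|---|---|
| spring | 20 mM | 26 mM | the very flask that is asked about, followed so far |  |
| dusk | 10 mM | 26 mM | run made earlier |  |
| flask | 20 mM | 26.0 mM |  | 15 d |

| run | time / d | Z / % | L / % | Q / % |
|---|---|---|---|---|
| spring | 0.167 | 18 | 2 | 69 |
| spring | 0.500 | 35 | 6 | 45 |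
| spring | 0.833 | 43 | 10 | 33 |
| spring | 1.25 | 49 | 15 | 22 |
| spring | 1.67 | 52 | 17 | 20 |
| spring | 2.50 | 48 | 19 | 12 |
| spring | 3.00 | 48 | 18 | 7 |
| dusk | 0.833 | 46 | 12 | 27 |
| dusk | 1.25 | 54 | 16 | 18 |
| dusk | 2.08 | 53 | 18 | 6 |
| dusk | 3.00 | 54 | 22 | 5 |
| dusk | 5.00 | 45 | 26 | 0 |
| dusk | 6.00 | 41 | 22 | 0 |
| dusk | 10.0 | 32 | 23 | 0 |

(standard deviation of a reading: 1.5 percentage points)

1. share of Z in Z plus L at 15 min
2. share of Z in Z plus L at 10 h
3. share of Z in Z plus L at 15 d

Two views part over the latest time. The first view gave the forecast, 97%, 86% and 45%, and holds that “L plateaus near 23% while Z decays to something unseen”, so Z goes on falling.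

My own view is that Z and the unseen material come to a balance. In the dusk run at 10.0 d, Q reads 0%, Z 32% and L 23%. That gives the hold ratio, the unseen share over Z once Q is used up, as 1.41, a reading with its scatter. The balance then gives Z as the charge less L, divided by one plus the hold ratio. Taking L from that dusk reading, I reckon Z at 32.0% and a share of 58.2% at 15 d.

The flask gives 99.4%, 85.9% and 54.8%. The forecast holds at the first two times but is 9.8 percentage points low at the last, and my share is 3.4 points high. Z stands at 29.3% at 15.0 d and 28.0% at 150 d. The decay view has its region earlier, where Z fell from 49.0% at 1.50 d to 36.2% at 7.50 d.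

    J + E → L (k = 8.10 × 10⁻⁴ L mol⁻¹ s⁻¹)
    Q ⇌ E (K = 0.380, k = 9.80 × 10⁻⁶ s⁻¹)
    Q + J → Z (k = 5.90 × 10⁻⁴ L mol⁻¹ s⁻¹)
    Z ⇌ D (K = 1.70, k = 2.00 × 10⁻⁶ s⁻¹)

The unseen material is E and D, and the relaxation half-life of Z and D, both ways together, is 2.53 d, short against 15 d. With this flask's L of 24.2%, the hold ratio gives Z 31.5%, and the flask holds 29.3%. The neighbouring flask, charged with 100 mM of J, ends with L at 11.9%, so the same balance gives Z 36.6% and a share of 75.5%. That neighbouring flask ends with Z at 33.6% and a share of 73.9%.

Readings and results were computed for substances that don't exist.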